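## Plan

Labels: ring A is the enal-bearing arene (C1 side chain, C3–O–C7', C4–O–C8', C5–OMe). Ring B is the 1,4-dioxane, ring C is the guaiacyl ring on C7', and C9' is the CH2OH carbon on C8'.
Retrosynthesis: remove the MOM group from the ring C phenol, cut the C1–vinyl bond (Heck), raise C9' to a carboxamide, then cut ring B at C7'–C8' and at O(C7')–C3 together. This leaves MOM-vanillin and a (2-iodoaryloxy)acetamide built from 4-bromoguaiacol, chloroacetyl chloride and 7-azaindoline.
Enabling feature: in ring B the array O–C7'–C8'(C9')–O is a syn glycolate aldol once C9' is a carbonyl. The oxygen born on C7' lies six atoms round from C3 of ring A, the carbon ortho to the C4–O–C8' ether oxygen, so an iodine on C3 lets that same metal alkoxide close ring B.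
Forward order: rings A and C are bought and the C8'–C9' unit is hung on the C4 oxygen. Ring B arises in step 5 together with the union of the two halves; C9' is then reduced, the enal is joined to C1 and the phenol is freed. The helpers leave as follows: iodine in step 5, the azaindoline amide and the amide oxidation level in step 6, MOM in step 8.
Stereochemistry: C7' and C8' both come from the chiral bisphosphine on the copper enolate (syn aldol). They pass unchanged through the O-arylation (syn gives trans) and are not touched afterwards; the trans ring is also the thermodynamic one at C7'.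

Key step: step 5

Assumption: the copper/DTBM-SEGPHOS enolate is formed with the ligand enantiomer that delivers the drawn configuration. Both enantiomers are equally available, and the choice changes nothing else.

## Route

Step 1
Reactants: 1 4-bromo-2-methoxyphenol
Product: 2 4-bromo-2-iodo-6-methoxyphenol
Conditions: NIS, p-TsOH (10 mol %), MeCN, 0 °C to rt
Reagents that add atoms: N-iodosuccinimide O=C1CCC(=O)N1I
Why: Electrophilic aromatic iodination, in which the free hydroxyl is the strongest director and its para position is blocked by bromine, so iodine should enter the only free ortho position, the later C3 of ring A.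

Step 2
Reactants: 3 7-azaindoline (2,3-dihydro-1H-pyrrolo[2,3-b]pyridine); 4 chloroacetyl chloride
Product: 5 1-(chloroacetyl)-7-azaindoline
Conditions: K2CO3, CH2Cl2, 0 °C to rt
Reagents that add atoms: none
Why: N-acylation of the secondary amine by the acid chloride (Schotten–Baumann type), the acyl chloride being far more electrophilic than the alkyl chloride.

Step 3
Reactants: 2 4-bromo-2-iodo-6-methoxyphenol; 5 1-(chloroacetyl)-7-azaindoline
Product: 6 1-[(4-bromo-2-iodo-6-methoxyphenoxy)acetyl]-7-azaindoline
Conditions: K2CO3, KI (10 mol %), DMF, 60 °C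
Reagents that add atoms: none
Why: Williamson ether synthesis, in which the phenoxide displaces the activated alpha-chloride of the amide and neither aryl halide reacts under these conditions.

Step 4
Reactants: 7 vanillin
Product: 8 3-methoxy-4-(methoxymethoxy)benzaldehyde
Conditions: MOMCl, K2CO3, acetone, rt
Reagents that add atoms: chloromethyl methyl ether COCCl
Why: O-alkylation of the phenoxide to the MOM acetal, which keeps the aldehyde electrophilic, withstands base, hydride and Heck conditions, and leaves with dilute acid.

Step 5
Reactants: 6 1-[(4-bromo-2-iodo-6-methoxyphenoxy)acetyl]-7-azaindoline; 8 3-methoxy-4-(methoxymethoxy)benzaldehyde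
Product: 10 trans-(7'S,8'R)-benzodioxane 7-azaindoline amide, via syn-aldol adduct 9 (not isolated)
Conditions: [Cu(MeCN)4]PF6 (10 mol %), DTBM-SEGPHOS (11 mol %, enantiomer giving the 7'S,8'R adduct), 2-tert-butyl-1,1,3,3-tetramethylguanidine (10 mol %), THF, −40 °C; then Cs2CO3, 3,4,7,8-tetramethyl-1,10-phenanthroline (20 mol %), −40 to 40 °C
Reagents that add atoms: none
Why: Proposed new method: the copper/bisphosphine cation binds the amide oxygen and pyridine nitrogen of 6, the guanidine removes the acidified C8' proton, and the resulting Z-configured enolate of monovalent copper adds to aldehyde 8 to form C7'–C8' and the copper alkoxide of 9; on warming with Cs2CO3 this alkoxide, which is exactly the nucleophile of an Ullmann ether synthesis and is held beside the metal by the N,O-chelating amide, undergoes oxidative addition of the neighbouring C3–I bond (trivalent copper in a seven-membered metallacycle) and reductive elimination to form O–C3. The closest known reaction types are the copper/bisphosphine-catalysed direct aldol addition of alpha-heteroatom-substituted 7-azaindoline amides to aromatic aldehydes and the copper-catalysed intramolecular O-arylation of 2-(2-halophenoxy)alkanols to 1,4-benzodioxanes, and only their merger on one metal in one flask is new. Ring B is the only ring closed, in a 6-exo mode (the C–I bond that breaks lies outside the new ring), whereas arylation of the enolate carbon would need a four-membered benzoxete and is excluded. C8' is set by the ligand-shielded face of the Z-enolate and C7' by a closed chair-like transition state with ring C equatorial, which should give the syn adduct, and since the O-arylation touches neither centre syn maps onto the trans ring B. The step needs iodide over bromide selectivity (weaker C–I bond, and only C3 lies within reach of the alkoxide), addition to 8 alone (6 has no competing electrophilic carbonyl and 8 cannot enolise) and ring closure in preference to retro-aldol cleavage, which the irreversible C–O bond formation should secure by draining the aldol equilibrium, the diequatorial trans closure being the faster one.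

Step 6
Reactants: 10 trans-(7'S,8'R)-benzodioxane 7-azaindoline amide
Product: 12 trans-(7'S,8'S)-bromo alcohol, via alpha-aryloxy aldehyde 11 (not isolated)
Conditions: LiAlH4, THF, −40 °C; then NaBH4, MeOH, −40 to 0 °C
Reagents that add atoms: none
Why: Partial amide reduction followed by borohydride reduction, in which the azaindoline amide gives a chelated tetrahedral adduct (as an N-methoxy-N-methyl amide does) that collapses only on the methanol quench, where NaBH4 reduces aldehyde 11 at once, so C8' should keep its spatial arrangement (the descriptor changes from R to S by priority only).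

Step 7
Reactants: 12 trans-(7'S,8'S)-bromo alcohol; 13 acrolein diethyl acetal
Product: 15 O-MOM-(7'S,8'S)-nocomtal, via cinnamyl diethyl acetal 14 (not isolated)
Conditions: Pd(OAc)2 (3 mol %), n-Bu4NOAc, K2CO3, KCl, DMF, 90 °C; then 2 M HCl, rt
Reagents that add atoms: water O
Why: Mizoroki–Heck reaction on zerovalent palladium formed in the flask, in which syn insertion and syn beta-hydride elimination toward the benzylic hydrogen give the E-cinnamyl acetal, brief dilute acid unmasks the enal, and no stereocentre carries an acidic hydrogen any more.

Step 8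
Reactants: 15 O-MOM-(7'S,8'S)-nocomtal
Product: 16 (7'S,8'S)-nocomtal
Conditions: 3 M HCl, THF, 45 °C
Reagents that add atoms: none
Why: Acid-catalysed hydrolysis of the aryl MOM acetal, which the enal and the primary alcohol tolerate; C8' has no pathway to epimerise, and any reversible ionisation of the p-hydroxybenzylic C7'–O bond can only return the more stable trans ring B.

## Compound list

1 | 4-bromo-2-methoxyphenol | COc1cc(Br)ccc1O | starting material
2 | 4-bromo-2-iodo-6-methoxyphenol | COc1cc(Br)cc(I)c1O | intermediate
3 | 7-azaindoline (2,3-dihydro-1H-pyrrolo[2,3-b]pyridine) | C1Cc2cccnc2N1 | starting material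
4 | chloroacetyl chloride | ClCC(=O)Cl | starting material
5 | 1-(chloroacetyl)-7-azaindoline | O=C(CCl)N1CCc2cccnc21 | intermediate
6 | 1-[(4-bromo-2-iodo-6-methoxyphenoxy)acetyl]-7-azaindoline | COc1cc(Br)cc(I)c1OCC(=O)N1CCc2cccnc21 | intermediate
7 | vanillin | COc1cc(C=O)ccc1O | starting material
8 | 3-methoxy-4-(methoxymethoxy)benzaldehyde | COCOc1ccc(C=O)cc1OC | intermediate
9 | syn aldol adduct, (2R,3S)-2-(4-bromo-2-iodo-6-methoxyphenoxy)-3-hydroxy-3-[3-methoxy-4-(methoxymethoxy)phenyl]-1-(7-azaindolin-1-yl)propan-1-one (7'S,8'R), present as its copper alkoxide | COCOc1ccc([C@H](O)[C@@H](Oc2c(I)cc(Br)cc2OC)C(=O)N3CCc4cccnc43)cc1OC | intermediate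
10 | trans amide, [(2S,3R)-7-bromo-5-methoxy-2-[3-methoxy-4-(methoxymethoxy)phenyl]-2,3-dihydro-1,4-benzodioxin-3-yl](7-azaindolin-1-yl)methanone (7'S,8'R) | COCOc1ccc([C@@H]2Oc3cc(Br)cc(OC)c3O[C@H]2C(=O)N4CCc5cccnc54)cc1OC | intermediate
11 | trans aldehyde, (2S,3R)-7-bromo-5-methoxy-2-[3-methoxy-4-(methoxymethoxy)phenyl]-2,3-dihydro-1,4-benzodioxine-3-carbaldehyde | COCOc1ccc([C@@H]2Oc3cc(Br)cc(OC)c3O[C@H]2C=O)cc1OC | intermediate
12 | trans alcohol, [(2S,3S)-7-bromo-5-methoxy-2-[3-methoxy-4-(methoxymethoxy)phenyl]-2,3-dihydro-1,4-benzodioxin-3-yl]methanol (7'S,8'S) | COCOc1ccc([C@@H]2Oc3cc(Br)cc(OC)c3O[C@H]2CO)cc1OC | intermediate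
13 | acrolein diethyl acetal (3,3-diethoxyprop-1-ene) | C=CC(OCC)OCC | starting material
14 | (E)-cinnamyl diethyl acetal of 12 (ring A C1–CH=CH–CH(OEt)2, 7'S,8'S) | COCOc1ccc([C@@H]2Oc3cc(/C=C/C(OCC)OCC)cc(OC)c3O[C@H]2CO)cc1OC | intermediate
15 | O-MOM-(7'S,8'S)-nocomtal, (E)-3-[(2S,3S)-3-(hydroxymethyl)-5-methoxy-2-[3-methoxy-4-(methoxymethoxy)phenyl]-2,3-dihydro-1,4-benzodioxin-7-yl]prop-2-enal | COCOc1ccc([C@@H]2Oc3cc(/C=C/C=O)cc(OC)c3O[C@H]2CO)cc1OC | intermediate
16 | (7'S,8'S)-nocomtal | COc1cc([C@@H]2Oc3cc(/C=C/C=O)cc(OC)c3O[C@H]2CO)ccc1O | target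

## Step count and risks

Total step count: 8. Longest linear sequence: 6 (steps 1, 3, 5, 6, 7, 8).

**1. Step 5.**
- On warming, retro-aldol cleavage or dehydration of the aldolate may outrun the O-arylation.
- The electron-rich aldehyde may turn over slowly.
- Copper-assisted enolisation of the product, with reversible beta-elimination of the ring A aryloxide, may erode the configuration.

The fallback uses known chemistry only, sets out from 2 and 8, and returns at 12. Phenol 2 is alkylated with sodium chloroacetate (aq. NaOH, reflux) to (4-bromo-2-iodo-6-methoxyphenoxy)acetic acid F1. Its pivalic mixed anhydride (PivCl, Et3N, LiCl, THF) acylates (R)-4-benzyloxazolidin-2-one to the N-(aryloxyacetyl)oxazolidinone F2. An Evans syn aldol reaction (Bu2BOTf, Et3N, CH2Cl2, −78 to 0 °C, then 8, H2O2 work-up) should give the syn aldol imide F3. LiBH4 (THF, MeOH, 0 °C) removes the auxiliary to give the 1,3-diol F4. TBSCl and imidazole mask the primary hydroxyl, which would otherwise also close a six-membered ring, as the primary silyl ether F5. A separate intramolecular Ullmann ether synthesis (CuI, 3,4,7,8-tetramethyl-1,10-phenanthroline, Cs2CO3, toluene, 80 °C) has no retro-aldol or enolisation pathway and closes ring B to the ring-closed silyl ether F6. n-Bu4NF then gives 12.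

**2. Step 6.**
- Epimerisation at C8' or beta-elimination of the ring A aryloxide may occur while the aldehyde is free in basic methanol.
- The chelated adduct may collapse incompletely.

The fallback sets out from 10 and returns at 16. Aqueous HCl in dioxane (60 °C) hydrolyses the protonated azaindoline amide together with the MOM ether to the phenolic carboxylic acid F7. BH3·SMe2 (THF, 0 °C to rt) reduces the acid without passing through a free aldehyde to the phenolic bromo alcohol F8. The Heck reaction with 13 under the conditions of step 7 gives the phenolic cinnamyl acetal F9. The dilute HCl work-up delivers 16 directly.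

**3. Step 7.**
- Beta-hydride elimination toward the acetal carbon leads to the saturated ester manifold.
- Oxidative addition to the electron-rich bromide may be slow.
- The catalyst may precipitate.

The fallback sets out from 12 and returns at 15. The alcohol is deprotonated and the bromide exchanged with n-BuLi (2.2 equiv, THF, −78 °C), and a DMF quench gives the ring A benzaldehyde F10. A Wittig reaction with (triphenylphosphoranylidene)acetaldehyde (toluene, 80 °C) should then give the E-enal 15.

## Further compounds

F1 | step 5 | (4-bromo-2-iodo-6-methoxyphenoxy)acetic acid | COc1cc(Br)cc(I)c1OCC(=O)O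
F2 | step 5 | (R)-4-benzyl-3-[(4-bromo-2-iodo-6-methoxyphenoxy)acetyl]oxazolidin-2-one | COc1cc(Br)cc(I)c1OCC(=O)N1C(=O)OC[C@H]1Cc1ccccc1
F3 | step 5 | syn aldol imide (7'S,8'R; auxiliary 4R) | COCOc1ccc([C@H](O)[C@@H](Oc2c(I)cc(Br)cc2OC)C(=O)N3C(=O)OC[C@H]3Cc4ccccc4)cc1OC
F4 | step 5 | (7'S,8'S)-1,3-diol, 2-(4-bromo-2-iodo-6-methoxyphenoxy)-1-[3-methoxy-4-(methoxymethoxy)phenyl]propane-1,3-diol | COCOc1ccc([C@H](O)[C@@H](Oc2c(I)cc(Br)cc2OC)CO)cc1OC
F5 | step 5 | primary TBS ether of F4 | COCOc1ccc([C@H](O)[C@@H](Oc2c(I)cc(Br)cc2OC)CO[Si](C)(C)C(C)(C)C)cc1OC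
F6 | step 5 | TBS ether of 12 (trans, 7'S,8'S) | COCOc1ccc([C@@H]2Oc3cc(Br)cc(OC)c3O[C@H]2CO[Si](C)(C)C(C)(C)C)cc1OC
F7 | step 6 | trans phenolic carboxylic acid (7'S,8'R) | COc1cc([C@@H]2Oc3cc(Br)cc(OC)c3O[C@H]2C(=O)O)ccc1O
F8 | step 6 | trans phenolic bromo alcohol (7'S,8'S) | COc1cc([C@@H]2Oc3cc(Br)cc(OC)c3O[C@H]2CO)ccc1O
F9 | step 6 | phenolic (E)-cinnamyl diethyl acetal (7'S,8'S) | COc1cc([C@@H]2Oc3cc(/C=C/C(OCC)OCC)cc(OC)c3O[C@H]2CO)ccc1O
F10 | step 7 | ring A benzaldehyde (7'S,8'S), CHO in place of Br in 12 | COCOc1ccc([C@@H]2Oc3cc(C=O)cc(OC)c3O[C@H]2CO)cc1OC
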